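The readings were computed for substances that don't exist.

**Conserved charge.** Starting material and what forms from it add up to the whole charge from the end of the 8.0 s feed onward. Suppose each starting material that reacts takes one partner. Turnovers are then capped by the partner equivalents, the partner charged per starting material charged, here 0.800 for the flask. Above one equivalent, the cap is the whole charge.

| flask | starting material | partner | remark | time |
|---|---|---|---|---|
| north-east | 0.46 M (fed, over 8.0 s) | 0.18 M | run made earlier |  |
| south | 0.46 M (fed, over 8.0 s) | 0.74 M | run made earlier |  |
| south-west | 0.92 M (fed, over 8.0 s) | 0.368 M | run made earlier |  |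
| flask | 0.46 M (fed, over 8.0 s) | 0.368 M |  | 40 min |

| run | time / min | intermediate B / % | target / % |
|---|---|---|---|
| north-east | 0.333 | 2 | 0 |
| north-east | 0.667 | 6 | 1 |
| north-east | 1.50 | 11 | 0 |
| north-east | 3.00 | 8 | 3 |
| north-east | 8.00 | 3 | 5 |
| north-east | 15.0 | 1 | 0 |
| north-east | 30.0 | 0 | 0 |
| south | 0.333 | 17 | 2 |
| south | 0.667 | 27 | 0 |
| south | 1.50 | 22 | 1 |
| south | 3.00 | 16 | 5 |
| south | 8.00 | 2 | 0 |
| south | 15.0 | 0 | 0 |
| south | 30.0 | 0 | 0 |
| south-west | 0.333 | 9 | 1 |
| south-west | 1.00 | 10 | 3 |
| south-west | 3.00 | 6 | 5 |
| south-west | 10.0 | 0 | 0 |
| south-west | 30.0 | 3 | 0 |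

(each reading ± 2 percentage points)

- the analysis behind the earlier runs scatters by 2 percentage points, standard deviation

- the best time, 40 min at the latest, for intermediate B
- the amount of intermediate B, in percent of the starting material charged, at that time

**Odd pair.** The south-west run holds twice the partner of the north-east run, yet its highest reading of intermediate B is 10 % against 11 %.

**Counting turnovers.** The south-west run also holds twice the starting material, so its equivalents are 0.400 against 0.391, nearly the same cap. Each peak reading is about a quarter of its cap, and so is the south run's 27 % of the whole charge. Their mean share is 0.267, so I reckon 21.4 % for the flask.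

**The forecast.** With “yield tracking the partner/starting-material ratio”, the forecast gives 19 % (15 % to 23 %) at 1 min (0.6 min to 1.6 min). My figure stands higher than its 19 %.

    target ⇌ isomer of the product (K = 11.0, k = 0.00560 /s)
    intermediate A ⇌ intermediate B (K = 1.90, k = 0.570 /s)
    partner + intermediate B ⇌ intermediate C (K = 1.30 /M, k = 0.0390 /M/s)
    intermediate A → decomposed reagent (k = 0.0280 /s)
    intermediate C ⇌ target (K = 1.10, k = 0.0190 /s)
    starting material + partner → intermediate A (k = 0.0360 /M/s)

**The flask.** The flask gives 17.3 % at 1.33 min, inside the forecast's ranges and 0.216 of its cap, less than my share. The cap is 80.0 %, as counted. Partner is the limiting reagent, falling to 0.15 % at 40.0 min with 21 % of starting material left, against 20.0 % by the count. The largest single effect holding the flask below the cap is the way back from intermediate B to intermediate A: without it, the highest intermediate B is 67.4 %. A neighbour flask with 0.478 equiv of partner counts 52.2 % left and holds 53 %.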